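The amounts told me what to watch: the east flask held G at 0.950 equiv and J at 0.800 equiv to D, yet Gu levelled off near 62.8%, while the south-west run, with the same equivalents at twice the concentration, levelled off near 72.6%.

| flask | D | G | X | J | temperature | remark | time |
|---|---|---|---|---|---|---|---|
| east | 0.20 M | 0.95 equiv | 2 equiv | 0.80 equiv | 5 °C | the very flask that is asked about, followed so far |  |
| south-west | 0.40 M | 0.95 equiv | 2 equiv | 0.80 equiv | 5 °C | run made earlier |  |
| flask | 0.20 M | 0.950 equiv | 2.00 equiv | 0.800 equiv | 5 °C |  | 8.0 d |

| run | time / d | Gu / % |
|---|---|---|
| east | 0.333 | 5.0 |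
| east | 0.833 | 25.0 |
| east | 1.67 | 45.5 |
| east | 2.50 | 56.5 |
| east | 4.00 | 62.8 |
| east | 5.00 | 61.8 |
| south-west | 0.250 | 13.0 |
| south-west | 0.500 | 32.2 |
| south-west | 0.833 | 49.5 |
| south-west | 1.25 | 58.9 |
| south-west | 2.00 | 69.5 |
| south-west | 4.00 | 72.6 |

(standard deviation of a reading: 1 percentage point)

* Gu, in percent of the D first charged, at 8.0 d
* the option that brings most further Gu ("none" if no option brings more than 2 percentage points) (amber / red / blue / ochre / none)
* Gu present, in percent of the D first charged, after amber
* Gu present, in percent of the D first charged, after red

- amber: at 8.0 d raise the temperature by 10 K, then wait 8.0 d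
- red: at 8.0 d add D, 50.0% of the amount charged, then wait 8.0 d
- blue: at 8.0 d add X, 50.0% of the amount charged, then wait 8.0 d
- ochre: change nothing and wait 8.0 d more

- what is added takes up no volume worth counting
- a reading or a percentage of Gu counts all its forms, free or not
- the earlier runs do not show what temperature does; that part of a forecast is a guess

I read this as a contest for G, with a second-order step taking G with D and a first-order loss taking G away. Dividing the two rates and integrating in closed form gives: G lost = s · ln(D charged / D left), where s is the ratio of the loss constant to the step's constant. Taking Gu as the D used, and charged G less that D as the G lost, I got 0.0651 M from the east readings and 0.0692 M from the south-west ones. Their mean, 0.0672 M, is the sharing concentration: the level of D at which G goes as fast to the loss as to D. I therefore expected the flask to stay close to its plateau at 8.0 d, with any further gain needing G to come back from the loss, which the readings could not show.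

The forecast, holding that “A plateau that rises with concentration suggests a reversible association”, gave 62.5%, red as best, 59% after amber and 75% after red.

The flask gave 65.9%, and amber brought the most, a gain of 12 percentage points to 77.6%, against 6.6 points for red, which reached 72.5%.

    Ve ⇌ Gu, rate k1*(cs1 - [Gu]) while solid is left; crystals form when [Gu] > cs1 (solubility = 0.180 M, k = 0.398 h⁻¹)
    J + E → Gu (k = 1.52 L mol⁻¹ h⁻¹, Ea = 53.0 kJ mol⁻¹)
    D + G → Q (k = 0.539 L mol⁻¹ h⁻¹, Ea = 71.0 kJ mol⁻¹)
    G ⇌ Z (K = 17.0, k = 0.0378 h⁻¹, Ea = 87.0 kJ mol⁻¹, ΔH = −8.00 kJ mol⁻¹)
    X + Q → E (k = 0.206 L mol⁻¹ h⁻¹, Ea = 52.0 kJ mol⁻¹)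
    (constants at 5 °C)

The loss was the step from G to Z. At 0.800 d, with D at 45.4%, my rule gave 0.0531 M lost, and the flask held Z at 0.0539 M. At 8.00 d, with D at 32.8%, it gave 0.0749 M, but Z stood at 0.0540 M and G, the first charge to run out, at 0.871%, so the difference had returned to react; the limiting reagent is J, whose charge allows 80.0% of Gu. The largest single effect on amber's gain was the step from G to Z, both ways, for without it amber gained 0.2 points; a part of that step, the way back from Z to G, shows the same, since without it amber gained 0.017 points.

In the neighbour charged with 0.380 equiv of G, the share of D used is small enough to replace the logarithm by the share itself, so s predicts G/(D + s), or 28.4%. That flask gave 29.2%, with 70.5% of its D left.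

All runs come from a simulation for substances that don't exist, and the scatter is random.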